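The vessel was stirred, at constant volume and one temperature, and the flasks differed in which charge went in slowly.

| flask | starting material | coupling partner | capture agent | remark | time |
|---|---|---|---|---|---|
| Thursday's | 10 mM | 0.70 equiv | 0.20 mM | run made earlier |  |
| Monday's | 6.7 mM | 0.70 equiv | 0.20 mM | run made earlier |  |
| Saturday's | 15 mM | 0.70 equiv | 0.20 mM | run made earlier |  |
| theta | 10 mM | 0.700 equiv (fed, over 25 s) | 0.200 mM | all else is in the flask from the start; the feed brings no volume worth counting | 2.0 min |
| zeta | 10 mM | 0.700 equiv | 0.200 mM | everything together at the start | 2.0 min |
| epsilon | 10 mM (fed, over 25 s) | 0.700 equiv | 0.200 mM | all else is in the flask from the start; the feed brings no volume worth counting | 2.0 min |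

1. the flask with the highest amount of target, in percent of the starting material charged ("all alike" if they lie within 1.5 percentage points) (theta / zeta / epsilon / all alike)
2. final target, as a percentage of the starting material charged, in theta
3. final target, as a percentage of the starting material charged, in zeta
4. final target, as a percentage of the starting material charged, in epsilon

- the analysis behind the earlier runs scatters by 1.5 percentage points, standard deviation

| run | time / s | target / % | starting material / % |
|---|---|---|---|
| Thursday's | 10.0 | 18 | 0 |
| Thursday's | 30.0 | 25 | 0 |
| Thursday's | 60.0 | 28 | 0 |
| Thursday's | 80.0 | 26 | 1 |
| Thursday's | 120 | 24 | 0 |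
| Monday's | 10.0 | 17 | 0 |
| Monday's | 20.0 | 23 | 0 |
| Monday's | 40.0 | 29 | 0 |
| Monday's | 80.0 | 30 | 3 |
| Saturday's | 15.0 | 22 | 0 |
| Saturday's | 30.0 | 25 | 1 |
| Saturday's | 40.0 | 25 | 0 |
| Saturday's | 60.0 | 23 | 0 |
| Saturday's | 80.0 | 23 | 3 |

(each reading ± 1.5 percentage points)

I read Thursday's table downwards. At 10.0 s the starting material already read 0%, yet target read 18% and climbed to 28% at 60.0 s, so target was coming from an unseen intermediate. Then the climb stopped, with 24% at 120 s. That peak is 40.0% of the partner charge, a reading of its selectivity, and I took it that the rest of the partner had been lost some other way.

The first row against the peak gave the time constant of the climb, 9.71 s. I called this the partner's working time: how long a dose of partner went on making target. Monday's column gave 12.0 s and Saturday's 7.07 s, so as a reading it was longer in the dilute flask than in the concentrated one.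

The crossing was the feed time, since 25 s is longer than the working time. In epsilon the partner stands from the start, while the starting material arrives on average after 12.5 s, which is longer than the working time. Scaling Thursday's peak by the working time over the working time plus that wait, I reckoned 12.2%. In theta, c(coupling partner) should stand near feed rate times working time, 2.72 mM, less than the 7.00 mM that zeta starts with, so I expected a better share there. My order was theta, then zeta near Thursday's values, then epsilon.

The forecast differed: it named epsilon, with 18% in theta, 25% in zeta and 38% in epsilon, holding that with the starting material fed “waste drops and target rises”.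

Theta gave the most target, 38.3%, against 27.9% in zeta and 15.5% in epsilon.

    coupling partner + open intermediate → target (k = 12.0 M⁻¹ s⁻¹)
    2 coupling partner → self-condensation product (k = 18.0 M⁻¹ s⁻¹)
    starting material + open intermediate → side product (k = 43.0 M⁻¹ s⁻¹)
    starting material → open intermediate (k = 0.990 s⁻¹)
    open intermediate + capture agent → trapped intermediate (k = 2.70 M⁻¹ s⁻¹)

At the end of theta's feed, c(coupling partner) stood at 2.06 mM, which is 29.4% of its own charge and less than the 2.72 mM I had reckoned; divided by the feed rate, that level gives 7.35 s, shorter than the working time of 9.71 s. I read that working time at 0.70 equiv, so I reckoned no level for the neighbour of theta charged with 2.80 equiv. That flask's 62.2% of target was 22.2% of its partner charge, less than theta's 54.8%.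

Readings and results are simulated from invented constants.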